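Retrosynthesis: the O7–prenyl ether is cut first, then ring C of the isoflavone at two bonds, O1–C8a and C4–C4a, which are made together in one aryne annulation.
Enabling feature: O1 and C4 sit on the adjacent ring-A carbons C8a and C4a, and the oxygen on C5, next to C4a, polarises a C4a≡C8a aryne so that an oxygen nucleophile enters at C8a and the carbanion appears at C4a.
Forward: a 3,5-bis(benzyloxy) o-silylaryl triflate (ring A, three steps) and the enol of a methyl α-formyl arylacetate (ring B plus C2, C3, C4; three steps) are joined, and ring C, the only ring built, closes in the same operation.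
End game: hydrogenolysis frees 5-OH and 7-OH, the C4 carbonyl then differentiates them (chelated 5-OH is spared, 7-OH is prenylated), and mild acid removes the two MOM groups.
Stereochemistry: the target has no stereocentre; only the Z geometry of the enolate matters, and it is consumed in the ring closure.

Key step: step 7

Remark: the target contains no stereocentre and no stereogenic double bond, so it is a single achiral compound and no enantiocontrol is required.
Remark: phenoxides that form reversibly under K2CO3 or amine bases are regarded as the conjugate bases of the numbered phenols and are not numbered separately.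

Step 1
Reactants: 1 3,5-bis(benzyloxy)phenol
Product: 2 3,5-bis(benzyloxy)phenyl N-isopropylcarbamate
Conditions: i-PrNCO, Et3N (cat.), CH2Cl2, rt
Reagents that add atoms: isopropyl isocyanate, CC(C)N=C=O
Why: Base-catalysed addition of a phenol to an isocyanate (carbamoylation) is clean for electron-rich phenols and installs a directing group that is later removable under mild base.

Step 2
Reactants: 2 3,5-bis(benzyloxy)phenyl N-isopropylcarbamate
Product: 6 3,5-bis(benzyloxy)-2-(trimethylsilyl)phenyl N-isopropylcarbamate, via N-TBS carbamate 3 (not isolated), via ortho-lithiated N-TBS carbamate 4 (not isolated), via C-TMS N-TBS carbamate 5 (not isolated)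
Conditions: TBSOTf, TMEDA, Et2O, 0 °C → rt; n-BuLi, TMEDA, −78 °C; TMSCl, −78 °C → rt; aq. NaHSO4
Reagents that add atoms: chlorotrimethylsilane, C[Si](C)(C)Cl
Why: Directed ortho-metalation of an O-aryl carbamate whose N–H is masked in situ as the N-silyl derivative: carbamate and neighbouring benzyloxy oxygen jointly direct the base to C2, which is equivalent to C6 by symmetry so only one regioisomer can arise, the aryllithium is silylated by TMSCl, and the labile N–Si bond is hydrolysed on acidic work-up.

Step 3
Reactants: 6 3,5-bis(benzyloxy)-2-(trimethylsilyl)phenyl N-isopropylcarbamate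
Product: 8 3,5-bis(benzyloxy)-2-(trimethylsilyl)phenyl trifluoromethanesulfonate, via silyl phenol 7 (not isolated)
Conditions: DBU, Et2NH, MeCN, 40 °C; then PhNTf2, rt
Reagents that add atoms: N-phenylbis(trifluoromethanesulfonimide), O=S(=O)(N(c1ccccc1)S(=O)(=O)C(F)(F)F)C(F)(F)F
Why: E1cB cleavage of the N-monoalkyl carbamate by DBU releases the phenoxide and isopropyl isocyanate, which diethylamine traps as a urea, and the phenoxide is triflated in the same pot (phenol triflation) under fluoride-free conditions that leave the aryl–silicon bond intact.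

Step 4
Reactants: 9 2,4-dihydroxyphenylacetic acid
Product: 10 methyl 2,4-dihydroxyphenylacetate
Conditions: MeOH, H2SO4 (cat.), reflux
Reagents that add atoms: methanol, CO
Why: Fischer esterification in a large excess of methanol gives the methyl ester and keeps the o-hydroxy ester open rather than closed to the benzofuranone.

Step 5
Reactants: 10 methyl 2,4-dihydroxyphenylacetate
Product: 11 methyl 2,4-bis(methoxymethoxy)phenylacetate
Conditions: MOMCl, i-Pr2NEt, CH2Cl2, 0 °C → rt
Reagents that add atoms: chloromethyl methyl ether, COCCl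
Why: O-alkylation of both phenols with the α-chloro ether under amine base (MOM protection) is routine and gives acetals stable to NaH, fluoride and hydrogenolysis.

Step 6
Reactants: 11 methyl 2,4-bis(methoxymethoxy)phenylacetate; 12 methyl formate
Product: 14 methyl (Z)-3-hydroxy-2-[2,4-bis(methoxymethoxy)phenyl]acrylate, via sodium enolate 13 (not isolated)
Conditions: NaH, HCO2Me, THF, 0 °C → rt; then cold dilute HCl to pH 5
Reagents that add atoms: none
Why: Crossed Claisen condensation of the arylacetate enolate with non-enolisable methyl formate is driven by formation of the stabilised enolate 13, and careful acidification should give the α-formyl ester as its hydrogen-bonded Z enol, used without purification.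

Step 7
Reactants: 8 3,5-bis(benzyloxy)-2-(trimethylsilyl)phenyl trifluoromethanesulfonate; 14 methyl (Z)-3-hydroxy-2-[2,4-bis(methoxymethoxy)phenyl]acrylate
Product: 18 5,7-bis(benzyloxy)-2',4'-bis(methoxymethoxy)isoflavone, via cesium enolate 15 (not isolated), via 3,5-bis(benzyloxy)benzyne 16 (not isolated), via aryl anion adduct 17 (not isolated)
Conditions: Cs2CO3 (1.1 equiv), THF, rt; then CsF (3 equiv), 8 added slowly, 65 °C
Reagents that add atoms: none
Why: Proposed new method: fluoride strips the silyl group from 8 and triflate leaves to give aryne 16; the oxygen of the preformed cesium enolate 15 adds to the aryne carbon remote from the flanking benzyloxy group (O1–C8a), and the aryl anion 17 that appears beside that benzyloxy group attacks the cis methyl ester and expels methoxide (C4–C4a). The closest known reaction type is the fluoride-induced annulation of arynes with methyl salicylates to xanthones, in which a phenoxide adds and the aryl anion then substitutes the ester; here the phenoxide is replaced by the enolate oxygen of an α-formyl arylacetate, which has not been shown. The pyranone ring, the only ring formed, closes by 6-exo-trig attack of the aryl anion on the ester carbonyl. No stereocentre is created. The step needs aryne regioselectivity, secured by the inductive pull of the benzyloxy oxygen that ends up on C5; O- rather than C-arylation, favoured because the enolate carbon is fully substituted and screened by the twisted ortho-substituted aryl ring while the formyl oxygen is unhindered; and ring closure rather than protonation of 17, favoured by the Z geometry of the cesium-chelated enolate in THF and by deprotonating 14 before any aryne is released.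

Step 8
Reactants: 18 5,7-bis(benzyloxy)-2',4'-bis(methoxymethoxy)isoflavone
Product: 19 5,7-dihydroxy-2',4'-bis(methoxymethoxy)isoflavone
Conditions: H2 (1 atm), 10% Pd/C, EtOAc–THF, rt
Reagents that add atoms: none
Why: Heterogeneous hydrogenolysis of aryl benzyl ethers is much faster than hydrogenation of the C2=C3 bond of an isoflavone, and the MOM acetals are inert under these neutral conditions if hydrogen uptake is stopped after two equivalents.

Step 9
Reactants: 19 5,7-dihydroxy-2',4'-bis(methoxymethoxy)isoflavone; 20 prenyl bromide (1-bromo-3-methylbut-2-ene)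
Product: 21 5-hydroxy-2',4'-bis(methoxymethoxy)-7-(prenyloxy)isoflavone
Conditions: K2CO3, acetone, 50 °C
Reagents that add atoms: none
Why: Williamson etherification under weak base alkylates only 7-OH, the most acidic phenol (vinylogous acid through C4=O), because 5-OH is held in a hydrogen bond to the C4 carbonyl and is neither deprotonated nor nucleophilic under these conditions.

Step 10
Reactants: 21 5-hydroxy-2',4'-bis(methoxymethoxy)-7-(prenyloxy)isoflavone
Product: 22 5,2',4'-trihydroxy-7-(prenyloxy)isoflavone (target)
Conditions: aq. HCl (3 M), MeOH–THF, rt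
Reagents that add atoms: none
Why: Acid-catalysed acetal exchange with methanol removes both MOM groups as dimethoxymethane, while dilute acid at room temperature should be too mild to ionise the allylic aryl ether or add to the trisubstituted alkene.

Compound list
1 | 3,5-bis(benzyloxy)phenol | Oc1cc(OCc2ccccc2)cc(OCc2ccccc2)c1 | starting material
2 | 3,5-bis(benzyloxy)phenyl N-isopropylcarbamate | CC(C)NC(=O)Oc1cc(OCc2ccccc2)cc(OCc2ccccc2)c1 | intermediate
3 | 3,5-bis(benzyloxy)phenyl N-(tert-butyldimethylsilyl)-N-isopropylcarbamate | CC(C)N(C(=O)Oc1cc(OCc2ccccc2)cc(OCc2ccccc2)c1)[Si](C)(C)C(C)(C)C | intermediate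
4 | [2,4-bis(benzyloxy)-6-{[N-(tert-butyldimethylsilyl)-N-isopropylcarbamoyl]oxy}phenyl]lithium | CC(C)N(C(=O)Oc1cc(OCc2ccccc2)cc(OCc2ccccc2)c1[Li])[Si](C)(C)C(C)(C)C | intermediate
5 | 3,5-bis(benzyloxy)-2-(trimethylsilyl)phenyl N-(tert-butyldimethylsilyl)-N-isopropylcarbamate | CC(C)N(C(=O)Oc1cc(OCc2ccccc2)cc(OCc2ccccc2)c1[Si](C)(C)C)[Si](C)(C)C(C)(C)C | intermediate
6 | 3,5-bis(benzyloxy)-2-(trimethylsilyl)phenyl N-isopropylcarbamate | CC(C)NC(=O)Oc1cc(OCc2ccccc2)cc(OCc2ccccc2)c1[Si](C)(C)C | intermediate
7 | 3,5-bis(benzyloxy)-2-(trimethylsilyl)phenol | Oc1cc(OCc2ccccc2)cc(OCc2ccccc2)c1[Si](C)(C)C | intermediate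
8 | 3,5-bis(benzyloxy)-2-(trimethylsilyl)phenyl trifluoromethanesulfonate | C[Si](C)(C)c1c(OCc2ccccc2)cc(OCc2ccccc2)cc1OS(=O)(=O)C(F)(F)F | intermediate
9 | 2,4-dihydroxyphenylacetic acid | OC(=O)Cc1ccc(O)cc1O | starting material
10 | methyl 2,4-dihydroxyphenylacetate | COC(=O)Cc1ccc(O)cc1O | intermediate
11 | methyl 2,4-bis(methoxymethoxy)phenylacetate | COCOc1ccc(CC(=O)OC)c(OCOC)c1 | intermediate
12 | methyl formate | COC=O | starting material
13 | sodium (Z)-3-methoxy-2-[2,4-bis(methoxymethoxy)phenyl]-3-oxoprop-1-en-1-olate | [Na+].[O-]/C=C(\C(=O)OC)c1ccc(OCOC)cc1OCOC | intermediate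
14 | methyl (Z)-3-hydroxy-2-[2,4-bis(methoxymethoxy)phenyl]acrylate | O/C=C(\C(=O)OC)c1ccc(OCOC)cc1OCOC | intermediate
15 | cesium (Z)-3-methoxy-2-[2,4-bis(methoxymethoxy)phenyl]-3-oxoprop-1-en-1-olate | [Cs+].[O-]/C=C(\C(=O)OC)c1ccc(OCOC)cc1OCOC | intermediate
16 | 3,5-bis(benzyloxy)benzyne (1,2-didehydro-3,5-bis(benzyloxy)benzene) | C1(OCc2ccccc2)=CC(OCc2ccccc2)=CC#C1 | intermediate
17 | cesium 2,4-bis(benzyloxy)-6-{[(Z)-3-methoxy-2-[2,4-bis(methoxymethoxy)phenyl]-3-oxoprop-1-en-1-yl]oxy}benzen-1-ide | c1(O/C=C(\C(=O)OC)c2ccc(OCOC)cc2OCOC)cc(OCc2ccccc2)cc(OCc2ccccc2)[c-]1.[Cs+] | intermediate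
18 | 5,7-bis(benzyloxy)-2',4'-bis(methoxymethoxy)isoflavone [5,7-bis(benzyloxy)-3-[2,4-bis(methoxymethoxy)phenyl]-4H-chromen-4-one] | O=c1c(-c2ccc(OCOC)cc2OCOC)coc2cc(OCc3ccccc3)cc(OCc3ccccc3)c12 | intermediate
19 | 5,7-dihydroxy-2',4'-bis(methoxymethoxy)isoflavone | O=c1c(-c2ccc(OCOC)cc2OCOC)coc2cc(O)cc(O)c12 | intermediate
20 | prenyl bromide (1-bromo-3-methylbut-2-ene) | CC(C)=CCBr | starting material
21 | 5-hydroxy-2',4'-bis(methoxymethoxy)-7-(prenyloxy)isoflavone | CC(C)=CCOc1cc(O)c2c(=O)c(-c3ccc(OCOC)cc3OCOC)coc2c1 | intermediate
22 | 5,2',4'-trihydroxy-7-(prenyloxy)isoflavone [3-(2,4-dihydroxyphenyl)-5-hydroxy-7-(3-methylbut-2-enyloxy)-4H-chromen-4-one] | CC(C)=CCOc1cc(O)c2c(=O)c(-c3ccc(O)cc3O)coc2c1 | target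

Total step count: 10.
Longest linear sequence: 7 steps (1, 2, 3, 7, 8, 9, 10 from compound 1; the branch 4, 5, 6, 7, 8, 9, 10 from compound 9 is equally long).

Steps most likely to fail

Risk 1 (step 7, the proposed new method). The ambident enolate may arylate at carbon, after which the aryl anion would add to the formyl group and the acyl group would migrate (insertion into the C–CHO bond). Alternatively the aryl anion may be protonated before it reaches the ester, leaving an open aryl vinyl ether. The fallback uses only known chemistry, sets out from 11 and 8, and returns at 18. Ester 11 is saponified (LiOH, THF–H2O, rt) to 2,4-bis(methoxymethoxy)phenylacetic acid F1. F1 and 8 with CsF in THF in a sealed tube at 125 °C should undergo the known insertion of an aryne (here 16) into the O–C(acyl) bond of a carboxylic acid: O-arylation of the carboxylate is followed by O→C acyl shift onto the neighbouring aryl anion, with the same alkoxy-controlled regiochemistry. This should give the deoxybenzoin 1-[2,4-bis(benzyloxy)-6-hydroxyphenyl]-2-[2,4-bis(methoxymethoxy)phenyl]ethan-1-one F2. Heating F2 with DMF dimethyl acetal in toluene at 90 °C should form the enaminone (E)-1-[2,4-bis(benzyloxy)-6-hydroxyphenyl]-3-(dimethylamino)-2-[2,4-bis(methoxymethoxy)phenyl]prop-2-en-1-one F3, which cyclises with loss of dimethylamine to isoflavone 18.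

Risk 2 (step 10). While the two ordinary aryl MOM ethers are being cleaved, the acid may ionise the allylic aryl ether (loss of the prenyl group) or add methanol or HCl across the trisubstituted alkene. The fallback reverses the order of events, sets out from 19 and returns at 22. With no prenyl group present, 19 is deprotected under more forcing acid (aq. HCl, MeOH, 50 °C) to 5,7,2',4'-tetrahydroxyisoflavone F4. F4 is then alkylated with 20 (1.0 equiv) and K2CO3 (1.0 equiv) in DMF at 0 °C → rt. With one equivalent of base only 7-OH, the most acidic phenol, is ionised; the chelated 5-OH and the less acidic ring-B phenols should remain protonated, so 22 should be the main product.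

Risk 3 (step 2). n-BuLi may metalate a benzylic OCH2 position (followed by 1,2-Wittig shift), ortho-lithiation may be incomplete, or the lithiated carbamate may undergo anionic ortho-Fries migration on warming. The fallback replaces deprotonation by halogen–metal exchange, sets out from 1 and returns at 8, bypassing steps 1–3. Bromination of 1 (NBS, CH2Cl2, −78 °C) at the less hindered activated position between OH and OBn should give 2-bromo-3,5-bis(benzyloxy)phenol F5, separated from any 4-bromo isomer. Silylation (HMDS, THF, 70 °C, then evaporation) gives [2-bromo-3,5-bis(benzyloxy)phenoxy]trimethylsilane F6. n-BuLi in THF at −100 °C effects bromine–lithium exchange to [2,4-bis(benzyloxy)-6-(trimethylsilyloxy)phenyl]lithium F7, which undergoes 1,3-O→C silyl migration (retro-Brook rearrangement) to lithium 3,5-bis(benzyloxy)-2-(trimethylsilyl)phenoxide F8. Trapping with Tf2O at −100 → −78 °C gives 8.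

Further compounds
F1 | step 7 | 2,4-bis(methoxymethoxy)phenylacetic acid | COCOc1ccc(CC(=O)O)c(OCOC)c1
F2 | step 7 | 1-[2,4-bis(benzyloxy)-6-hydroxyphenyl]-2-[2,4-bis(methoxymethoxy)phenyl]ethan-1-one | COCOc1ccc(CC(=O)c2c(O)cc(OCc3ccccc3)cc2OCc2ccccc2)c(OCOC)c1
F3 | step 7 | (E)-1-[2,4-bis(benzyloxy)-6-hydroxyphenyl]-3-(dimethylamino)-2-[2,4-bis(methoxymethoxy)phenyl]prop-2-en-1-one | CN(C)/C=C(/C(=O)c1c(O)cc(OCc2ccccc2)cc1OCc1ccccc1)c1ccc(OCOC)cc1OCOC
F4 | step 10 | 5,7,2',4'-tetrahydroxyisoflavone | O=c1c(-c2ccc(O)cc2O)coc2cc(O)cc(O)c12
F5 | step 2 | 2-bromo-3,5-bis(benzyloxy)phenol | Oc1cc(OCc2ccccc2)cc(OCc2ccccc2)c1Br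
F6 | step 2 | [2-bromo-3,5-bis(benzyloxy)phenoxy]trimethylsilane | C[Si](C)(C)Oc1cc(OCc2ccccc2)cc(OCc2ccccc2)c1Br
F7 | step 2 | [2,4-bis(benzyloxy)-6-(trimethylsilyloxy)phenyl]lithium | C[Si](C)(C)Oc1cc(OCc2ccccc2)cc(OCc2ccccc2)c1[Li]
F8 | step 2 | lithium 3,5-bis(benzyloxy)-2-(trimethylsilyl)phenoxide | [Li+].[O-]c1cc(OCc2ccccc2)cc(OCc2ccccc2)c1[Si](C)(C)C
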